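1. I start from the leftover: c(left-handed substrate) beside c(right-handed substrate), both in percent of the two charged together.

| setting | larch | alder | elm | flask |
|---|---|---|---|---|
| left-handed substrate | 20 mM | 20 mM | 10 mM | 20 mM |
| right-handed substrate | 20 mM | 20 mM | 10 mM | 20 mM |
| gas | 4.6 mM (held) | 4.6 mM (held) | 4.6 mM (held) | 4.6 mM (held) |
| free catalyst | 0.28 mol% | 0.44 mol% | 0.2 mol% | 0.2 mol% |
| remark | run made earlier | run made earlier | run made earlier |  |
| time |  |  |  | 1.5 h |

- larch (time / min: right-handed substrate / %, left-handed substrate / %): 15.0: 48.8, 8.4; 30.0: 48.3, 0.4; 40.0: 47.9, 0.3; 60.0: 46.3, 0.3; 80.0: 46.1, 0.1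
- alder (time / min: right-handed substrate / %, left-handed substrate / %): 6.00: 50.6, 29.5; 20.0: 48.7, 2.3; 30.0: 48.2, 0.4; 50.0: 47.0, 0.2; 80.0: 46.3, 0
- elm (time / min: right-handed substrate / %, left-handed substrate / %): 15.0: 49.3, 2.2; 30.0: 47.5, 0; 40.0: 47.7, 0; 60.0: 45.9, 0.4; 80.0: 46.2, 0

(each reading ± 0.3 percentage points)

- whether the excess of right-handed substrate over left-handed substrate among what is left of the two reaches 90% by 1.5 h (yes / no)
- the highest excess of right-handed substrate over left-handed substrate among what is left of the two up to 1.5 h

- free catalyst is single-handed; left-handed substrate and right-handed substrate are mirror images of each other, charged as a racemate, each of them at the stated concentration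
- at the start none of the gas is in solution

2. My bench rule says that, while c(left-handed substrate) is small beside c(right-handed substrate), the excess falls short of 100% by about 2 times the ratio of those two concentrations. Exactly, a wanted excess e needs their ratio to fall to (1-e)/(1+e).

3. For 90.0%, with the right-handed substrate taken as still 0.5 of the charge, the first round gives 2.63%.

4. I go round again with the alder reading of 48.7% at 20.0 min. This gives the allowed leftover, the c(left-handed substrate) at which the excess just reaches the wanted value: 2.56%. Alder reads 2.3% there, so it has about arrived.

5. If time goes inversely with loading, my estimate for the flask is 44.0 min, which is shorter than 1.5 h. I commit to yes.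

6. The rule has a border. The allowed leftover is 8.54 times the scatter, so readings can show it. But a leftover equal to the scatter, beside the alder reading of 46.3%, gives 98.7%, and an excess above that has a leftover inside the scatter of one reading.

7. The forecast says yes and 99.7%, with the left-handed substrate “consumed fast and goes to noise level”. Its top lies above my border.

8. The flask gives yes and >99.9%.

    partner + free catalyst + left-handed substrate → free catalyst + left-handed product (k = 2.83 × 10⁵ M⁻² s⁻¹)
    partner + free catalyst + right-handed substrate → free catalyst + right-handed product (k = 1.07 × 10⁵ M⁻² min⁻¹)
    2 free catalyst → spent catalyst (k = 4390 M⁻¹ min⁻¹)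
    gas ⇌ partner, rate k4*(csat - [partner]) (kL = 0.329 min⁻¹)
    partner ⇌ dormant form (K = 42.2, k = 0.0818 min⁻¹)

The flask reaches the wanted excess at 0.349 h, in about half of my scaled time, with 49.1% of right-handed substrate left. Scaled to that remainder, the allowed leftover becomes 2.58%. At 0.150 h the flask still held 21.6% of left-handed substrate, 8.44 times the allowed leftover. Elm, the second flask, reads 2.2% at 15.0 min, which is 0.859 of it.

The readings come from a simulation from invented constants, and the scatter is random.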